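The indenone is opened at C2–C6' and C3–C3a. This leads back to a diaryl ynone (ring A as the aroyl group, ring B on the alkyne) and a ring C/D diazonium salt. One radical cascade then makes both bonds and closes the five-membered ring. Two structural features are exploited. C6' of ring C is ortho to the ether carbon C1', so one nitrogen substituent first activates diaryl ether formation as NO2 and later departs as N2. C3a of ring A lies ortho to the C4 oxygen and para to the C6 oxygen, which makes it a good radical acceptor. Ring A carries two identical silyl ethers; all other phenols are acetates.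

Key step: step 13

Remark on the chemistry: the target SMILES holds no stereo descriptor, so no stereocentre or fixed axis has to be set. The carbinol centre made in step 8 is racemic and is erased in step 12. Locants: indenone C1–C7a (ring A = benzo ring); ring B = aryl on C3; ring C = aryl on C2 (C1' ether carbon, C2' hydroxyl, C4' methoxy, C6' bonded to C2); ring D = benzoate ring. The five starting materials are taken as catalogue chemicals.

Step 1
Reactants: 1 2-hydroxy-5-methoxy-3-nitrobenzaldehyde
Product: 3 2-chloro-5-methoxy-3-nitrobenzaldehyde, via aryloxyiminium chloride 2 (not isolated)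
Conditions: (COCl)2, DMF, −20 °C then 80 °C; aqueous work-up
Reagents that add atoms: oxalyl chloride, O=C(Cl)C(=O)Cl
Why: Vilsmeier-type deoxychlorination, in which the phenol is O-activated as an iminium ether and chloride displaces DMF by addition–elimination at a carbon flanked by nitro and formyl groups; this conversion is established for ortho-nitrophenols carrying a second acceptor, and a halide is chosen because sulfonate esters of such acidic phenols pass their sulfonyl group to a phenoxide instead of reacting at carbon.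

Step 2
Reactants: 3 2-chloro-5-methoxy-3-nitrobenzaldehyde; 4 methyl 2,6-dihydroxy-4-methylbenzoate
Product: 5 methyl 2-(2-formyl-4-methoxy-6-nitrophenoxy)-6-hydroxy-4-methylbenzoate
Conditions: K2CO3, DMF, 60 °C (4 in slight excess)
Reagents that add atoms: none
Why: Nucleophilic aromatic substitution activated by the ortho nitro and ortho formyl groups; the diol is symmetrical so either hydroxyl gives the same ether, and the remaining hydroxyl is hydrogen-bonded to the ester and hindered, which slows a second arylation.

Step 3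
Reactants: 5 methyl 2-(2-formyl-4-methoxy-6-nitrophenoxy)-6-hydroxy-4-methylbenzoate
Product: 7 methyl 2-hydroxy-6-(2-hydroxy-4-methoxy-6-nitrophenoxy)-4-methylbenzoate, via aryl formate 6 (not isolated)
Conditions: mCPBA, TFA (cat.), CH2Cl2, 0 °C to rt; then Et3N (cat.), MeOH, rt
Reagents that add atoms: 3-chloroperbenzoic acid, OOC(=O)c1cccc(Cl)c1
Why: Baeyer–Villiger (Dakin-type) oxidation under acidic peracid conditions, where the ortho aryloxy lone pair supports aryl migration in the Criegee adduct; alkaline H2O2 is avoided because without a free ortho or para hydroxyl it would stop at the benzoic acid, and the formate is then removed by mild methanolysis that leaves the hindered methyl ester alone.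

Step 4
Reactants: 7 methyl 2-hydroxy-6-(2-hydroxy-4-methoxy-6-nitrophenoxy)-4-methylbenzoate
Product: 8 methyl 2-acetoxy-6-(2-acetoxy-4-methoxy-6-nitrophenoxy)-4-methylbenzoate
Conditions: Ac2O, pyridine, DMAP (cat.), CH2Cl2, rt
Reagents that add atoms: acetic anhydride, CC(=O)OC(C)=O
Why: DMAP-catalysed O-acetylation caps both phenols with groups that neither couple with a diazonium ion nor offer weak C–H bonds to radicals.

Step 5
Reactants: 8 methyl 2-acetoxy-6-(2-acetoxy-4-methoxy-6-nitrophenoxy)-4-methylbenzoate
Product: 9 methyl 2-acetoxy-6-(2-acetoxy-6-amino-4-methoxyphenoxy)-4-methylbenzoate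
Conditions: H2 (1 atm), Pd/C, EtOAc, rt
Reagents that add atoms: none
Why: Catalytic hydrogenation of a nitroarene under neutral conditions spares acetates, ester and diaryl ether, and the aniline is carried on at once so that slow lactam formation with the ring D ester cannot set in.

Step 6
Reactants: 9 methyl 2-acetoxy-6-(2-acetoxy-6-amino-4-methoxyphenoxy)-4-methylbenzoate
Product: 10 3-acetoxy-2-[3-acetoxy-2-(methoxycarbonyl)-5-methylphenoxy]-5-methoxybenzenediazonium tetrafluoroborate
Conditions: t-BuONO, HBF4·OEt2, CH2Cl2, −15 to 0 °C; precipitation with Et2O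
Reagents that add atoms: tert-butyl nitrite, CC(C)(C)ON=O; tetrafluoroboric acid, [H+].F[B-](F)(F)F
Why: Diazotisation with an alkyl nitrite in a non-aqueous medium gives the isolable tetrafluoroborate without exposing the aryl acetates to hydrolysis.

Step 7
Reactants: 11 3,5-dihydroxybenzaldehyde
Product: 12 3,5-bis(tert-butyldimethylsilyloxy)benzaldehyde
Conditions: TBSCl, imidazole, DMF, rt
Reagents that add atoms: tert-butyldimethylsilyl chloride, CC(C)(C)[Si](C)(C)Cl
Why: Imidazole-promoted silylation puts two identical ethers on ring A; they keep the ring electron-rich, hold no activated O–CH2 hydrogen for an aryl radical to abstract, and later leave with fluoride under conditions that do not touch acetates.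

Step 8
Reactants: 12 3,5-bis(tert-butyldimethylsilyloxy)benzaldehyde; 13 ethynylmagnesium bromide
Product: 14 1-[3,5-bis(tert-butyldimethylsilyloxy)phenyl]prop-2-yn-1-ol (racemic)
Conditions: THF, 0 °C; aqueous NH4Cl
Reagents that add atoms: none
Why: Grignard 1,2-addition of the acetylide to the aldehyde brings in the future C2 and C3, and the new carbinol centre is formed without control because it is oxidised away in step 12.

Step 9
Reactants: 15 orcinol (5-methylbenzene-1,3-diol)
Product: 16 2-iodo-5-methylbenzene-1,3-diol
Conditions: I2, NaHCO3, H2O/THF, 0 °C to rt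
Reagents that add atoms: iodine, II
Why: Electrophilic iodination of a resorcinol in aqueous hydrogencarbonate goes to the carbon between the two hydroxyl groups, which is the attachment point of ring B.

Step 10
Reactants: 16 2-iodo-5-methylbenzene-1,3-diol
Product: 17 2-iodo-5-methyl-1,3-phenylene diacetate
Conditions: Ac2O, pyridine, CH2Cl2, rt
Reagents that add atoms: acetic anhydride, CC(=O)OC(C)=O
Why: O-Acetylation blocks benzofuran formation from the later ortho-alkynylphenol and places no hydrogen in a 1,5-relationship to the future C3 radical.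

Step 11
Reactants: 14 1-[3,5-bis(tert-butyldimethylsilyloxy)phenyl]prop-2-yn-1-ol; 17 2-iodo-5-methyl-1,3-phenylene diacetate
Product: 18 2-{3-[3,5-bis(tert-butyldimethylsilyloxy)phenyl]-3-hydroxyprop-1-yn-1-yl}-5-methyl-1,3-phenylene diacetate (racemic)
Conditions: PdCl2(PPh3)2 (5 mol %), CuI (10 mol %), Et3N, degassed THF, 45 °C
Reagents that add atoms: none
Why: Sonogashira coupling of an aryl iodide with a terminal propargylic alcohol under a tertiary amine leaves acetates and silyl ethers intact, and joining at the alcohol oxidation level avoids both an acid chloride and the liberation of a terminal alkyne next to base-labile acetates.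

Step 12
Reactants: 18 2-{3-[3,5-bis(tert-butyldimethylsilyloxy)phenyl]-3-hydroxyprop-1-yn-1-yl}-5-methyl-1,3-phenylene diacetate
Product: 19 1-[3,5-bis(tert-butyldimethylsilyloxy)phenyl]-3-(2,6-diacetoxy-4-methylphenyl)prop-2-yn-1-one
Conditions: activated MnO2, CH2Cl2, rt
Reagents that add atoms: none
Why: MnO2 oxidation of a doubly activated (benzylic and propargylic) alcohol is neutral and selective and gives the ynone without disturbing any protecting group.

Step 13
Reactants: 10 3-acetoxy-2-[3-acetoxy-2-(methoxycarbonyl)-5-methylphenoxy]-5-methoxybenzenediazonium tetrafluoroborate; 19 1-[3,5-bis(tert-butyldimethylsilyloxy)phenyl]-3-(2,6-diacetoxy-4-methylphenyl)prop-2-yn-1-one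
Product: 20 methyl 2-acetoxy-6-{2-acetoxy-6-[3-(2,6-diacetoxy-4-methylphenyl)-4,6-bis(tert-butyldimethylsilyloxy)-1-oxo-1H-inden-2-yl]-4-methoxyphenoxy}-4-methylbenzoate
Conditions: 19 (2.5 equiv, 0.4 M), Ru(bpy)3Cl2·6H2O (2 mol %), 2,6-di-tert-butylpyridine (1.2 equiv), degassed MeCN, blue LED, 20 °C, argon; 10 in MeCN added slowly by syringe pump; excess 19 recovered
Reagents that add atoms: none
Why: Photoexcited Ru(bpy)3Cl2 passes one electron to 10, N2 departs, and the σ radical on C6' of ring C adds to the alkyne carbon next to the carbonyl of 19 (C6'–C2), because the far alkyne carbon is screened by the two ortho acetoxy groups of ring B and because this orientation leaves a linear vinyl radical on C3 that is conjugated with ring B. That C3 radical attacks an ortho carbon of the aroyl ring (C3–C3a) in an intramolecular homolytic aromatic substitution, a five-membered closure through C3, C2, C1, C7a and C3a (5-exo-trig if the C3a=C4 bond is counted as the acceptor), after which the cyclohexadienyl radical is oxidised by trivalent ruthenium or by a second molecule of 10 and gives its proton to the hindered pyridine. The closest known reaction types are the radical addition–cyclisation cascades of 1,3-diarylpropynones that give 2-substituted 3-arylindenones and the photoredox Meerwein-type arylation of alkynes with arenediazonium salts. No stereocentre is created. The step needs chemoselectivity of the aryl radical for the alkyne over Pschorr-type attack on its own ring D and over hydrogen abstraction, which is secured by excess concentrated 19, slow addition of 10, a poor hydrogen-donor solvent and the absence of activated C–H bonds in the silyl and acetyl groups (a methyl or benzyl ether on ring B would sit in a 1,5-relationship to the C3 radical). Regioselectivity on ring A is settled by symmetry, since both ortho carbons are equivalent and each is ortho to one silyloxy group and para to the other, and the base keeps liberated HBF4 from stripping the silyl ethers and exposing phenols to azo coupling.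

Step 14
Reactants: 20 tetraacetyl 4,6-bis(silyloxy)indenone
Product: 21 methyl 2-acetoxy-6-{2-acetoxy-6-[3-(2,6-diacetoxy-4-methylphenyl)-4,6-dihydroxy-1-oxo-1H-inden-2-yl]-4-methoxyphenoxy}-4-methylbenzoate
Conditions: Et3N·3HF, THF, 0 °C to rt
Reagents that add atoms: none
Why: Fluoride-induced desilylation with a weakly acidic fluoride source frees only the two ring A phenols, since aryl acetates, the methyl ester and the indenone are inert to this reagent and no reactive by-product is released.

Step 15
Reactants: 21 tetraacetyl 4,6-dihydroxyindenone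
Product: 22 methyl 2-acetoxy-6-{2-acetoxy-6-[3-(2,6-diacetoxy-4-methylphenyl)-4-hydroxy-6-methoxy-1-oxo-1H-inden-2-yl]-4-methoxyphenoxy}-4-methylbenzoate
Conditions: MeOH (1.05 equiv), PPh3, DIAD, THF, 0 °C (PPh3 and DIAD premixed)
Reagents that add atoms: methanol, CO
Why: Mitsunobu etherification with one equivalent of methanol should pick the open C6 phenol, because the C4 phenol sits in the peri pocket under the two acetoxy groups of ring B, and the near-neutral medium avoids the acetyl migration that a carbonate base could trigger.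

Step 16
Reactants: 22 tetraacetyl 4-hydroxy-6-methoxyindenone
Product: 23 Ascomindone B
Conditions: K2CO3, degassed MeOH, argon, 0 °C to rt; then 1 M HCl
Reagents that add atoms: none
Why: Base-mediated methanolysis (Zemplén-type transesterification) removes all four aryl acetates, while exchange at the ring D methyl ester is degenerate in methanol, which also keeps the ester from lactonising with the C2' phenol.

Compound list
1 | 2-hydroxy-5-methoxy-3-nitrobenzaldehyde | O=Cc1cc(OC)cc([N+](=O)[O-])c1O | starting material
2 | N-[(2-formyl-4-methoxy-6-nitrophenoxy)methylidene]-N-methylmethanaminium chloride (not isolated) | O=Cc1cc(OC)cc([N+](=O)[O-])c1OC=[N+](C)C.[Cl-] | intermediate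
3 | 2-chloro-5-methoxy-3-nitrobenzaldehyde | O=Cc1cc(OC)cc([N+](=O)[O-])c1Cl | intermediate
4 | methyl 2,6-dihydroxy-4-methylbenzoate | COC(=O)c1c(O)cc(C)cc1O | starting material
5 | methyl 2-(2-formyl-4-methoxy-6-nitrophenoxy)-6-hydroxy-4-methylbenzoate | COC(=O)c1c(O)cc(C)cc1Oc1c(C=O)cc(OC)cc1[N+](=O)[O-] | intermediate
6 | methyl 2-[2-(formyloxy)-4-methoxy-6-nitrophenoxy]-6-hydroxy-4-methylbenzoate (not isolated) | COC(=O)c1c(O)cc(C)cc1Oc1c(OC=O)cc(OC)cc1[N+](=O)[O-] | intermediate
7 | methyl 2-hydroxy-6-(2-hydroxy-4-methoxy-6-nitrophenoxy)-4-methylbenzoate | COC(=O)c1c(O)cc(C)cc1Oc1c(O)cc(OC)cc1[N+](=O)[O-] | intermediate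
8 | methyl 2-acetoxy-6-(2-acetoxy-4-methoxy-6-nitrophenoxy)-4-methylbenzoate | COC(=O)c1c(OC(C)=O)cc(C)cc1Oc1c(OC(C)=O)cc(OC)cc1[N+](=O)[O-] | intermediate
9 | methyl 2-acetoxy-6-(2-acetoxy-6-amino-4-methoxyphenoxy)-4-methylbenzoate | COC(=O)c1c(OC(C)=O)cc(C)cc1Oc1c(OC(C)=O)cc(OC)cc1N | intermediate
10 | 3-acetoxy-2-[3-acetoxy-2-(methoxycarbonyl)-5-methylphenoxy]-5-methoxybenzenediazonium tetrafluoroborate | COC(=O)c1c(OC(C)=O)cc(C)cc1Oc1c(OC(C)=O)cc(OC)cc1[N+]#N.F[B-](F)(F)F | intermediate
11 | 3,5-dihydroxybenzaldehyde | O=Cc1cc(O)cc(O)c1 | starting material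
12 | 3,5-bis(tert-butyldimethylsilyloxy)benzaldehyde | O=Cc1cc(O[Si](C)(C)C(C)(C)C)cc(O[Si](C)(C)C(C)(C)C)c1 | intermediate
13 | ethynylmagnesium bromide | C#C[Mg]Br | starting material
14 | 1-[3,5-bis(tert-butyldimethylsilyloxy)phenyl]prop-2-yn-1-ol (racemic) | C#CC(O)c1cc(O[Si](C)(C)C(C)(C)C)cc(O[Si](C)(C)C(C)(C)C)c1 | intermediate
15 | orcinol | Cc1cc(O)cc(O)c1 | starting material
16 | 2-iodo-5-methylbenzene-1,3-diol | Cc1cc(O)c(I)c(O)c1 | intermediate
17 | 2-iodo-5-methyl-1,3-phenylene diacetate | Cc1cc(OC(C)=O)c(I)c(OC(C)=O)c1 | intermediate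
18 | 2-{3-[3,5-bis(tert-butyldimethylsilyloxy)phenyl]-3-hydroxyprop-1-yn-1-yl}-5-methyl-1,3-phenylene diacetate (racemic) | CC(=O)Oc1cc(C)cc(OC(C)=O)c1C#CC(O)c1cc(O[Si](C)(C)C(C)(C)C)cc(O[Si](C)(C)C(C)(C)C)c1 | intermediate
19 | 1-[3,5-bis(tert-butyldimethylsilyloxy)phenyl]-3-(2,6-diacetoxy-4-methylphenyl)prop-2-yn-1-one | CC(=O)Oc1cc(C)cc(OC(C)=O)c1C#CC(=O)c1cc(O[Si](C)(C)C(C)(C)C)cc(O[Si](C)(C)C(C)(C)C)c1 | intermediate
20 | tetraacetyl 4,6-bis(tert-butyldimethylsilyloxy)indenone (full name in step 13) | COC(=O)c1c(OC(C)=O)cc(C)cc1Oc1c(OC(C)=O)cc(OC)cc1C1=C(c2c(OC(C)=O)cc(C)cc2OC(C)=O)c2c(O[Si](C)(C)C(C)(C)C)cc(O[Si](C)(C)C(C)(C)C)cc2C1=O | intermediate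
21 | tetraacetyl 4,6-dihydroxyindenone (full name in step 14) | COC(=O)c1c(OC(C)=O)cc(C)cc1Oc1c(OC(C)=O)cc(OC)cc1C1=C(c2c(OC(C)=O)cc(C)cc2OC(C)=O)c2c(O)cc(O)cc2C1=O | intermediate
22 | tetraacetyl 4-hydroxy-6-methoxyindenone (full name in step 15) | COC(=O)c1c(OC(C)=O)cc(C)cc1Oc1c(OC(C)=O)cc(OC)cc1C1=C(c2c(OC(C)=O)cc(C)cc2OC(C)=O)c2c(O)cc(OC)cc2C1=O | intermediate
23 | Ascomindone B | COC(=O)c1c(O)cc(C)cc1Oc1c(O)cc(OC)cc1C1=C(c2c(O)cc(C)cc2O)c2c(O)cc(OC)cc2C1=O | target

Total step count: 16
Longest linear sequence: 10 steps (steps 1–6, then 13–16)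

Steps most likely to fail

Step 13. The aryl radical may be lost before it reaches the internal alkyne, by hydrogen abstraction from the medium or by closure onto its own ring D. After addition, the C3 radical may attack the ipso carbon of ring D instead of ring A.
The fallback forms the same two bonds one at a time by polar and metal-catalysed chemistry. It sets out from 10 and 19 and comes back at 20.
- Exchange of dinitrogen for iodide on 10 (NaI, MeCN, 0 °C) would give the aryl iodide F1.
- Syn-hydrostannation of 19 (Bu3SnH, Pd(PPh3)4, THF, 0 °C) places tin on the carbonyl-side carbon and would give the (E)-α-stannyl enone F2.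
- Stille coupling of the two (Pd2(dba)3, AsPh3, CuI, NMP, 50 °C) makes C6'–C2 with retention and would give the (Z)-α-aryl chalcone F3.
- Nazarov cyclisation onto the activated ring A (BF3·OEt2, CH2Cl2, 0 °C to rt) closes C3–C3a to the racemic trans-2,3-diarylindanone F4.
- Dehydrogenation with DDQ in dioxane restores the C2=C3 double bond of 20.

Step 3. Hydride migration in the Criegee adduct may outrun aryl migration, because the meta nitro group makes ring C electron-poor, so the oxidation may end at the carboxylic acid level.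
The fallback replaces the competing hydrogen by a methyl group, which migrates far less readily than even a nitroaryl group. It sets out from 5 and comes back at 8.
- MeTi(OiPr)3 (THF, −20 °C), which tolerates nitro and ester groups, would add to the aldehyde to give the racemic carbinol F5.
- Dess–Martin periodinane would give the methyl ketone F6.
- Ac2O/pyridine would cap the ring D phenol as the keto acetate F7.
- Baeyer–Villiger oxidation with trifluoroperacetic acid (urea·H2O2, (CF3CO)2O, Na2HPO4, CH2Cl2) delivers the C2' oxygen directly as its acetate, which is 8.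

Step 15. Discrimination between the two ring A phenols may be insufficient, so that methylation at C4 or at both oxygens, or acetyl migration towards C4–O, erodes the outcome.
The fallback moves the differentiation from the alkylation to the deprotection. It sets out from 20 and comes back at 22.
- A limited charge of Et3N·3HF at −20 °C should cleave the exposed C6 silyl ether first and give the C4-silylated C6-phenol F8. Unreacted 20 is recycled and over-cleaved material is 21.
- With a single free phenol, methylation (MeI, K2CO3, acetone, rt) has only one site and gives the C4-silylated C6-methyl ether F9.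
- Excess Et3N·3HF at 40 °C then frees the C4 phenol to give 22.

Further compounds
F1 | step 13 | methyl 2-acetoxy-6-(2-acetoxy-6-iodo-4-methoxyphenoxy)-4-methylbenzoate | COC(=O)c1c(OC(C)=O)cc(C)cc1Oc1c(OC(C)=O)cc(OC)cc1I
F2 | step 13 | (E)-1-[3,5-bis(tert-butyldimethylsilyloxy)phenyl]-3-(2,6-diacetoxy-4-methylphenyl)-2-(tributylstannyl)prop-2-en-1-one | CCCC[Sn](CCCC)(CCCC)/C(=C/c1c(OC(C)=O)cc(C)cc1OC(C)=O)C(=O)c1cc(O[Si](C)(C)C(C)(C)C)cc(O[Si](C)(C)C(C)(C)C)c1
F3 | step 13 | methyl 2-acetoxy-6-{2-acetoxy-6-[(Z)-1-[3,5-bis(tert-butyldimethylsilyloxy)phenyl]-3-(2,6-diacetoxy-4-methylphenyl)-1-oxoprop-2-en-2-yl]-4-methoxyphenoxy}-4-methylbenzoate | COC(=O)c1c(OC(C)=O)cc(C)cc1Oc1c(OC(C)=O)cc(OC)cc1/C(=C/c1c(OC(C)=O)cc(C)cc1OC(C)=O)C(=O)c1cc(O[Si](C)(C)C(C)(C)C)cc(O[Si](C)(C)C(C)(C)C)c1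
F4 | step 13 | trans-2,3-dihydro analogue of 20 (2,3-diarylindan-1-one, racemic, one enantiomer drawn) | O=C1[C@@H](c2cc(OC)cc(OC(C)=O)c2Oc2cc(C)cc(OC(C)=O)c2C(=O)OC)[C@H](c2c(OC(C)=O)cc(C)cc2OC(C)=O)c2c(O[Si](C)(C)C(C)(C)C)cc(O[Si](C)(C)C(C)(C)C)cc21
F5 | step 3 | methyl 2-hydroxy-6-[2-(1-hydroxyethyl)-4-methoxy-6-nitrophenoxy]-4-methylbenzoate (racemic) | COC(=O)c1c(O)cc(C)cc1Oc1c(C(C)O)cc(OC)cc1[N+](=O)[O-]
F6 | step 3 | methyl 2-(2-acetyl-4-methoxy-6-nitrophenoxy)-6-hydroxy-4-methylbenzoate | COC(=O)c1c(O)cc(C)cc1Oc1c(C(C)=O)cc(OC)cc1[N+](=O)[O-]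
F7 | step 3 | methyl 2-acetoxy-6-(2-acetyl-4-methoxy-6-nitrophenoxy)-4-methylbenzoate | COC(=O)c1c(OC(C)=O)cc(C)cc1Oc1c(C(C)=O)cc(OC)cc1[N+](=O)[O-]
F8 | step 15 | tetraacetyl 4-(tert-butyldimethylsilyloxy)-6-hydroxyindenone | COC(=O)c1c(OC(C)=O)cc(C)cc1Oc1c(OC(C)=O)cc(OC)cc1C1=C(c2c(OC(C)=O)cc(C)cc2OC(C)=O)c2c(O[Si](C)(C)C(C)(C)C)cc(O)cc2C1=O
F9 | step 15 | tetraacetyl 4-(tert-butyldimethylsilyloxy)-6-methoxyindenone | COC(=O)c1c(OC(C)=O)cc(C)cc1Oc1c(OC(C)=O)cc(OC)cc1C1=C(c2c(OC(C)=O)cc(C)cc2OC(C)=O)c2c(O[Si](C)(C)C(C)(C)C)cc(OC)cc2C1=O
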